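**Retrosynthetic overview**

- Target 26 ← bis-silyl ether 25 ← primary allylic alcohol 22 (angeloylation with angelic acid) ← exocyclic methylene compound 20 (singlet-oxygen ene reaction) ← spiro ketone 17 (carbonyl methylenation, then α-methylenation of the lactone).
- Feature: in the cyclohexene ring, the allylic carbinol carbon and the vinyl CH form a β-hydroxy ketone once the alkene carbon bearing CH2O-angelate is taken back to a ketone. The CH2–CH(OH) bond is cut, so an amine-catalysed intramolecular aldol of keto aldehyde 15 closes the six-membered ring, the only ring made in the route.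
- 15 ← keto aldehyde 9 by proline-catalysed α-aminoxylation with nitrosobenzene and silyl adjustment. 9 ← iminium-catalysed Mukaiyama–Michael addition of the fully substituted enol ether 7 to crotonaldehyde on the convex face (quaternary carbon and methyl centre).
- 7 ← enone 6 ← ketone 4 ← the alkene of bicyclic lactone 1, which supplies the cis-fused lactone/cyclopentane pair and the absolute configuration.

Key step: step 12

Remark: lactone 1 is taken as the commercial single (1R,5S) enantiomer. Locants follow 2-oxabicyclo[3.3.0]octane (O2, C3 carbonyl, C7 the later spiro carbon; exo = convex face, endo = concave lactone face). The six-membered ring is C1' (= C7), C2' (ketone, later the alkene carbon bearing CH2O), C3', C4' (new carbinol), C5' (second oxygenated carbon), C6' (CH–CH3). The C5' oxygen is carried as a triethylsilyl ether so that one Swern step can distinguish the primary from the secondary silyl ether.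

Step 1
Reactants: 1 (1R,5S)-2-oxabicyclo[3.3.0]oct-6-en-3-one
Product: 2 6-exo-bromo-7-endo-hydroxy-2-oxabicyclo[3.3.0]octan-3-one
Conditions: NBS, DMSO–H2O, 0 °C → rt
Reagents that add atoms: N-bromosuccinimide, O=C1CCC(=O)N1Br; water, O
Why: Bromohydrin formation: the bromonium ion forms on the convex face and water opens it anti from the concave face at C7, the carbon remote from the ring fusion (attack at C6 is blocked by the lactone CH2), which places Br exo at C6 and OH endo at C7; both centres are removed later, so only the regiochemistry counts.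

Step 2
Reactants: 2 bromohydrin
Product: 3 7-endo-hydroxy-2-oxabicyclo[3.3.0]octan-3-one
Conditions: Bu3SnH, AIBN (cat.), toluene, 80 °C
Reagents that add atoms: none
Why: Radical chain dehalogenation of the secondary bromide, to which the alcohol and the lactone are inert.

Step 3
Reactants: 3 hydroxy lactone
Product: 4 cis-2-oxabicyclo[3.3.0]octane-3,7-dione
Conditions: Dess–Martin periodinane, CH2Cl2, rt
Reagents that add atoms: none
Why: Dess–Martin oxidation under non-basic conditions, so that the β-acyloxy ketone should not open by E1cB loss of the lactone carboxylate.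

Step 4
Reactants: 4 keto lactone
Product: 5 7-exo-ethynyl-7-endo-hydroxy-2-oxabicyclo[3.3.0]octan-3-one
Conditions: HC≡CMgBr, CeCl3, THF, −78 °C; aq. NH4Cl
Reagents that add atoms: ethynylmagnesium bromide, C#C[Mg]Br
Why: Organocerium 1,2-addition to the ketone, which is far more electrophilic than the lactone; the weakly basic cerium acetylide should avoid enolisation and β-elimination, and although convex-face attack is expected the new centre is lost in step 5.

Step 5
Reactants: 5 propargylic alcohol
Product: 6 7-acetyl-2-oxabicyclo[3.3.0]oct-6-en-3-one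
Conditions: HCO2H (90% aq.), 90 °C
Reagents that add atoms: water, O
Why: Rupe rearrangement: dehydration of the tertiary propargylic alcohol to the enyne and Markovnikov hydration of the alkyne give the conjugated methyl ketone; loss of the proton from C6 rather than from C8 (next to the C–O carbon) is expected, and a double-bond isomer would give the same enol ether in step 6.

Step 6
Reactants: 6 enone
Product: 7 7-[1-(triethylsilyloxy)ethylidene]-2-oxabicyclo[3.3.0]octan-3-one (E/Z mixture)
Conditions: Et3SiH, RhCl(PPh3)3 (1 mol%), toluene, 50 °C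
Reagents that add atoms: triethylsilane, CC[SiH](CC)CC
Why: Rhodium-catalysed 1,4-hydrosilylation of the enone gives the fully substituted silyl enol ether regiospecifically and without base, so the lactone is untouched; the enol ether geometry is of no consequence.

Step 7
Reactants: 7 silyl enol ether; 8 (E)-crotonaldehyde
Product: 9 (3S)-3-(7-acetyl-3-oxo-2-oxabicyclo[3.3.0]oct-7-yl)butanal (acetyl endo and butanal chain exo at C7)
Conditions: (2R,5R)-5-benzyl-2-tert-butyl-3-methylimidazolidin-4-one (20 mol%), 2,4-dinitrobenzoic acid (20 mol%), CH2Cl2, H2O (2 equiv), −40 °C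
Reagents that add atoms: (E)-crotonaldehyde (8), C/C=C/C=O
Why: Iminium-catalysed Mukaiyama–Michael addition: the enol ether should attack the Si face of C3 of the (E)-iminium ion (the face left open by the (2R,5R) catalyst, by analogy with the established sense of induction), which sets the methyl-bearing centre, and it should react through its convex face away from the lactone ring, which sets the quaternary carbon; the two faces are controlled independently, so the E/Z ratio of 7 does not matter.

Step 8
Reactants: 9 keto aldehyde; 10 nitrosobenzene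
Product: 12 (2S,3R)-3-(7-acetyl-3-oxo-2-oxabicyclo[3.3.0]oct-7-yl)-2-(N-phenylaminooxy)butan-1-ol, via aminoxy aldehyde 11 (not isolated)
Conditions: D-proline (30 mol%), CHCl3, 4 °C; then EtOH, NaBH4, −20 °C
Reagents that add atoms: nitrosobenzene (10), O=Nc1ccccc1
Why: Proline-catalysed α-aminoxylation (O-selective nitroso aldol) through the aldehyde enamine, with D-proline chosen to give the 2S centre under catalyst control; the hindered methyl ketone should form an enamine much more slowly, and NaBH4 at low temperature should reduce only the aldehyde.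

Step 9
Reactants: 12 aminoxy alcohol
Product: 13 (2S,3R)-3-(7-acetyl-3-oxo-2-oxabicyclo[3.3.0]oct-7-yl)butane-1,2-diol
Conditions: H2 (1 atm), Pd/C, MeOH, rt
Reagents that add atoms: none
Why: Hydrogenolysis of the weak N–O bond releases the secondary alcohol and aniline without touching the ketone, the lactone or the stereocentres.

Step 10
Reactants: 13 diol
Product: 14 1,2-bis(triethylsilyl) ether of 13
Conditions: Et3SiCl, imidazole, DMAP (cat.), DMF, 0 °C → rt
Reagents that add atoms: chlorotriethylsilane, CC[Si](Cl)(CC)CC
Why: Silylation of both hydroxyl groups under basic conditions, which avoids acid-induced internal ketalisation of the diol with the ketone.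

Step 11
Reactants: 14 bis-silyl ether
Product: 15 (2S,3R)-3-(7-acetyl-3-oxo-2-oxabicyclo[3.3.0]oct-7-yl)-2-(triethylsilyloxy)butanal
Conditions: (COCl)2, DMSO, CH2Cl2, −78 → −40 °C; then Et3N, −78 → 0 °C
Reagents that add atoms: none
Why: Swern conditions cleave and oxidise the primary triethylsilyl ether directly to the aldehyde while the more hindered secondary silyl ether should survive, and the low temperature should keep the α-silyloxy centre from epimerising.

Step 12
Reactants: 15 keto aldehyde
Product: 16 spiro ketol (C2' ketone on the endo face of C7; 4'S hydroxyl, 5'S triethylsilyloxy and 6'R methyl all equatorial)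
Conditions: L-proline (30 mol%), DMSO, rt
Reagents that add atoms: none
Why: L-Proline condenses with the methyl ketone, which can form an enamine only toward CH3 because its other α-carbon is the quaternary spiro carbon, and the terminal enamine carbon adds to the aldehyde before hydrolysis of the iminium ion releases the ketol and the catalyst. The closest known reaction is the proline-catalysed intramolecular aldol addition of a methyl ketone of the Hajos–Parrish type, together with the proline aldolisations of keto aldehydes. The cyclohexanone ring closes in the 6-(enolendo)-exo-trig mode. The new carbinol centre C4' should be set in a chair-like transition state in which the silyloxy group (an axial one would be syn-axial to a CH2 of the spiro cyclopentane) and the methyl group are equatorial, so that the C–OSi bond lies antiperiplanar to the forming bond (polar Felkin–Anh alignment) and the aldehyde oxygen takes the equatorial position, where the carboxylic acid of L-proline, held on the methylene side of the enamine by the quaternary carbon, can reach it. The step needs the 4'S carbinol trans to the silyloxy group without dehydration or epimerisation next to the aldehyde: the equatorial alcohol is also the more stable product of this reversible aldol, proline at room temperature is not expected to dehydrate the ketol, and the hindered tertiary α-carbon of the aldehyde should form its own enamine only slowly.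

Step 13
Reactants: 16 spiro ketol
Product: 17 4'-O-triethylsilyl ether of 16
Conditions: Et3SiOTf, 2,6-lutidine, CH2Cl2, −78 °C
Reagents that add atoms: triethylsilyl trifluoromethanesulfonate, CC[Si](CC)(CC)OS(=O)(=O)C(F)(F)F
Why: Silyl triflate silylation of the hindered secondary alcohol at low temperature with a weak base, which should prevent retro-aldol cleavage or β-elimination of the ketol.

Step 14
Reactants: 17 spiro ketone
Product: 18 2'-methylene compound (exocyclic C=CH2 in place of the C2' ketone)
Conditions: Zn, CH2Br2, TiCl4, THF; then 17, CH2Cl2, 0 °C → rt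
Reagents that add atoms: dibromomethane, BrCBr
Why: Takai–Lombardo methylenation is non-basic and ketone-selective, so the hindered, β-silyloxy ketone is converted without enolate formation while the lactone and the silyl ethers are left alone; after this step the lactone is the only carbonyl group.

Step 15
Reactants: 18 methylene compound
Product: 20 α-methylene lactone (C4=CH2), via Mannich base 19 (not isolated)
Conditions: lithium diisopropylamide, THF, −78 °C; Me2N=CH2+ I−, −78 °C → rt; then MeI, rt; then aq. NaHCO3
Reagents that add atoms: dimethylmethylideneammonium iodide (Eschenmoser's salt), C=[N+](C)C.[I-]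
Why: Mannich aminomethylation of the lactone enolate (the only acidic site left) followed by quaternisation and E1cB loss of trimethylamine gives the exocyclic α-methylene lactone; no stereocentre remains at C4.

Step 16
Reactants: 20 diene
Product: 22 primary allylic alcohol (C2'–CH2OH with C2'=C3' ring alkene), via allylic hydroperoxide 21 (not isolated)
Conditions: O2, tetraphenylporphyrin (cat.), visible light, CH2Cl2, 0 °C; then PPh3, 0 °C
Reagents that add atoms: dioxygen, O=O
Why: Schenck ene reaction of singlet oxygen with the electron-rich 1,1-disubstituted alkene: oxygen bonds to the terminal CH2 and the only allylic hydrogens, those at C3', are abstracted, so the double bond moves into the ring without touching the C4' centre; the electron-poor α-methylene lactone is inert and PPh3 reduces the hydroperoxide.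

Step 17
Reactants: 22 allylic alcohol; 23 angelic acid
Product: 25 angelate ester bis(triethylsilyl) ether, via mixed anhydride 24 (not isolated)
Conditions: 2,4,6-Cl3C6H2COCl, Et3N, toluene, rt; then 22, 75 °C
Reagents that add atoms: angelic acid (23), C/C=C(/C)C(=O)O
Why: Yamaguchi-type esterification through the mixed anhydride, run without DMAP so that the Z-configured angelate should not isomerise to the tiglate; the alcohol attacks the less hindered angeloyl carbonyl.

Step 18
Reactants: 25 bis-silyl ether
Product: 26 target
Conditions: HF·pyridine, pyridine, THF, 0 °C → rt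
Reagents that add atoms: none
Why: Buffered fluoride cleavage of the two secondary triethylsilyl ethers, conditions under which the angelate, the α-methylene lactone and the allylic diol should be stable and no acyl migration is expected.

**Compound list**

1 | (1R,5S)-2-oxabicyclo[3.3.0]oct-6-en-3-one | C1C(=O)O[C@@H]2CC=C[C@H]12 | starting material
2 | 6-exo-bromo-7-endo-hydroxy-2-oxabicyclo[3.3.0]octan-3-one | C1C(=O)O[C@@H]2C[C@H](O)[C@@H](Br)[C@H]12 | intermediate
3 | 7-endo-hydroxy-2-oxabicyclo[3.3.0]octan-3-one | C1C(=O)O[C@@H]2C[C@H](O)C[C@H]12 | intermediate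
4 | cis-2-oxabicyclo[3.3.0]octane-3,7-dione | C1C(=O)O[C@@H]2CC(=O)C[C@H]12 | intermediate
5 | 7-exo-ethynyl-7-endo-hydroxy-2-oxabicyclo[3.3.0]octan-3-one | C1C(=O)O[C@@H]2C[C@@](O)(C#C)C[C@H]12 | intermediate
6 | 7-acetyl-2-oxabicyclo[3.3.0]oct-6-en-3-one | C1C(=O)O[C@@H]2CC(C(C)=O)=C[C@H]12 | intermediate
7 | 7-[1-(triethylsilyloxy)ethylidene]-2-oxabicyclo[3.3.0]octan-3-one (E/Z mixture) | C1C(=O)O[C@@H]2CC(=C(C)O[Si](CC)(CC)CC)C[C@H]12 | intermediate
8 | (E)-crotonaldehyde | C/C=C/C=O | starting material
9 | (3S)-3-(7-acetyl-3-oxo-2-oxabicyclo[3.3.0]oct-7-yl)butanal, acetyl endo | C1C(=O)O[C@@H]2C[C@@](C[C@H]12)(C(C)=O)[C@@H](C)CC=O | intermediate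
10 | nitrosobenzene | O=Nc1ccccc1 | starting material
11 | (2S,3R)-3-(7-acetyl-3-oxo-2-oxabicyclo[3.3.0]oct-7-yl)-2-(N-phenylaminooxy)butanal | C1C(=O)O[C@@H]2C[C@@](C[C@H]12)(C(C)=O)[C@@H](C)[C@H](ONc1ccccc1)C=O | intermediate
12 | (2S,3R)-3-(7-acetyl-3-oxo-2-oxabicyclo[3.3.0]oct-7-yl)-2-(N-phenylaminooxy)butan-1-ol | C1C(=O)O[C@@H]2C[C@@](C[C@H]12)(C(C)=O)[C@@H](C)[C@H](ONc1ccccc1)CO | intermediate
13 | (2S,3R)-3-(7-acetyl-3-oxo-2-oxabicyclo[3.3.0]oct-7-yl)butane-1,2-diol | C1C(=O)O[C@@H]2C[C@@](C[C@H]12)(C(C)=O)[C@@H](C)[C@H](O)CO | intermediate
14 | 1,2-bis(triethylsilyl) ether of 13 | C1C(=O)O[C@@H]2C[C@@](C[C@H]12)(C(C)=O)[C@@H](C)[C@H](O[Si](CC)(CC)CC)CO[Si](CC)(CC)CC | intermediate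
15 | (2S,3R)-3-(7-acetyl-3-oxo-2-oxabicyclo[3.3.0]oct-7-yl)-2-(triethylsilyloxy)butanal | C1C(=O)O[C@@H]2C[C@@](C[C@H]12)(C(C)=O)[C@@H](C)[C@H](O[Si](CC)(CC)CC)C=O | intermediate
16 | spiro ketol: C2' ketone, (4'S)-OH, (5'S)-OSiEt3, (6'R)-CH3 | C1C(=O)O[C@@H]2C[C@@]3(C[C@H]12)C(=O)C[C@H](O)[C@@H](O[Si](CC)(CC)CC)[C@@H]3C | intermediate
17 | 4',5'-bis(triethylsilyloxy) spiro ketone | C1C(=O)O[C@@H]2C[C@@]3(C[C@H]12)C(=O)C[C@H](O[Si](CC)(CC)CC)[C@@H](O[Si](CC)(CC)CC)[C@@H]3C | intermediate
18 | 2'-methylene-4',5'-bis(triethylsilyloxy) spiro lactone | C1C(=O)O[C@@H]2C[C@@]3(C[C@H]12)C(=C)C[C@H](O[Si](CC)(CC)CC)[C@@H](O[Si](CC)(CC)CC)[C@@H]3C | intermediate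
19 | 4-(dimethylaminomethyl) lactone from 18 (mixture at C4) | CN(C)CC1C(=O)O[C@@H]2C[C@@]3(C[C@H]12)C(=C)C[C@H](O[Si](CC)(CC)CC)[C@@H](O[Si](CC)(CC)CC)[C@@H]3C | intermediate
20 | 4-methylene lactone with 2'-methylene group | C=C1C(=O)O[C@@H]2C[C@@]3(C[C@H]12)C(=C)C[C@H](O[Si](CC)(CC)CC)[C@@H](O[Si](CC)(CC)CC)[C@@H]3C | intermediate
21 | 2'-(hydroperoxymethyl)-2'-ene | C=C1C(=O)O[C@@H]2C[C@@]3(C[C@H]12)C(COO)=C[C@H](O[Si](CC)(CC)CC)[C@@H](O[Si](CC)(CC)CC)[C@@H]3C | intermediate
22 | 2'-(hydroxymethyl)-2'-ene | C=C1C(=O)O[C@@H]2C[C@@]3(C[C@H]12)C(CO)=C[C@H](O[Si](CC)(CC)CC)[C@@H](O[Si](CC)(CC)CC)[C@@H]3C | intermediate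
23 | angelic acid, (Z)-2-methylbut-2-enoic acid | C/C=C(/C)C(=O)O | starting material
24 | angelic 2,4,6-trichlorobenzoic anhydride | C/C=C(/C)C(=O)OC(=O)c1c(Cl)cc(Cl)cc1Cl | intermediate
25 | angelate ester, 4',5'-bis(triethylsilyl) ether | C=C1C(=O)O[C@@H]2C[C@@]3(C[C@H]12)C(COC(=O)/C(C)=C\C)=C[C@H](O[Si](CC)(CC)CC)[C@@H](O[Si](CC)(CC)CC)[C@@H]3C | intermediate
26 | CNP0224912.1 | C=C1C(=O)O[C@@H]2C[C@@]3(C[C@H]12)C(COC(=O)/C(C)=C\C)=C[C@H](O)[C@@H](O)[C@@H]3C | target

Total step count: 18. Longest linear sequence: 18 steps (1 → 26).

**Steps most likely to fail**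

Step 12. Enamine formation at the hindered tert-alkyl methyl ketone may be slow, which would give enamine formation at the aldehyde (and epimerisation beside the silyloxy group) time to compete. The ring may also close through a hydrogen-bonded arrangement with the aldehyde oxygen axial, which would give the C4' epimer faster than it equilibrates.
Fallback: the same C3'–C4' bond is made by a Lewis-acid carbonyl-ene cyclisation instead of an aldol. Setting out from 14, Takai–Lombardo methylenation of the methyl ketone (Zn, CH2Br2, TiCl4) would give the isopropenyl compound F1. Swern treatment as in step 11 would give the ene aldehyde F2. Methylaluminium bis(4-bromo-2,6-di-tert-butylphenoxide) in CH2Cl2 at −78 °C should then close the ring with transfer of an allylic methyl hydrogen, giving the exocyclic methylene alcohol F3. The bulky aluminium-bound oxygen is expected to sit equatorial, trans to the silyloxy group. Silylation (Et3SiOTf, 2,6-lutidine) returns to the route at 18.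

Step 7. The fully substituted enol ether may add too slowly to the iminium ion, so that acid-promoted protodesilylation to the 7-acetyl lactone takes over. Discrimination between the convex and concave faces of C7 may also be insufficient.
Fallback: setting out from 7, iridium-catalysed branched-selective allylic alkylation with methyl (E)-but-2-enyl carbonate ([Ir(cod)Cl]2, a Feringa-type phosphoramidite of the enantiomer that gives the S methyl centre, CsF, ZnF2, THF, 50 °C) would give the butenyl ketone F4. Hydroboration with 9-BBN and oxidation with NaBO3 would give the primary alcohol F5, and Dess–Martin oxidation returns to the route at 9.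

Step 16. The ene reaction of the hindered 1,1-disubstituted alkene beside the quaternary carbon may be sluggish, so that long irradiation leads to further oxidation of the product alkene.
Fallback: setting out from 20, ene-type chlorination with HOCl generated from Ca(OCl)2 and CO2 (CH2Cl2–H2O, 0 °C) should give the allylic chloride F6 with the same double-bond shift. Displacement with cesium angelate (23, Cs2CO3, DMF, rt) gives the ester without any risk of angelate isomerisation and returns to the route at 25, leaving out steps 16 and 17.

**Further compounds**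

F1 | step 12 | (2S,3R)-3-(7-isopropenyl-3-oxo-2-oxabicyclo[3.3.0]oct-7-yl)butane-1,2-diol bis(triethylsilyl) ether | C1C(=O)O[C@@H]2C[C@@](C[C@H]12)(C(C)=C)[C@@H](C)[C@H](O[Si](CC)(CC)CC)CO[Si](CC)(CC)CC
F2 | step 12 | (2S,3R)-3-(7-isopropenyl-3-oxo-2-oxabicyclo[3.3.0]oct-7-yl)-2-(triethylsilyloxy)butanal | C1C(=O)O[C@@H]2C[C@@](C[C@H]12)(C(C)=C)[C@@H](C)[C@H](O[Si](CC)(CC)CC)C=O
F3 | step 12 | 2'-methylene-(4'S)-hydroxy-(5'S)-triethylsilyloxy spiro lactone | C1C(=O)O[C@@H]2C[C@@]3(C[C@H]12)C(=C)C[C@H](O)[C@@H](O[Si](CC)(CC)CC)[C@@H]3C
F4 | step 7 | 7-acetyl-7-[(2S)-but-3-en-2-yl]-2-oxabicyclo[3.3.0]octan-3-one, acetyl endo | C1C(=O)O[C@@H]2C[C@@](C[C@H]12)(C(C)=O)[C@@H](C)C=C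
F5 | step 7 | (3S)-3-(7-acetyl-3-oxo-2-oxabicyclo[3.3.0]oct-7-yl)butan-1-ol | C1C(=O)O[C@@H]2C[C@@](C[C@H]12)(C(C)=O)[C@@H](C)CCO
F6 | step 16 | 2'-(chloromethyl)-2'-ene bis(triethylsilyl) ether with 4-methylene lactone | C=C1C(=O)O[C@@H]2C[C@@]3(C[C@H]12)C(CCl)=C[C@H](O[Si](CC)(CC)CC)[C@@H](O[Si](CC)(CC)CC)[C@@H]3C
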